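**Remarks before the route**

- Remark on labels: carbon labels C1–C15 are those of the germacranolide skeleton of the target (epoxide C1–C10, carbinol C3, alkene C4=C5, lactone oxygen on C6, ester on C8, carbonyl C12, methylene C13, methyls C14 and C15). Compound numbers are plain arabic numerals.
- Remark on the chemistry (assumption): the sense of the hydrolytic kinetic resolution in step 13 is assigned by analogy with propylene oxide and 2-vinyloxirane (the (S,S) cobalt complex is taken to leave the S epoxide, so the (R,R) complex is used here). If the opposite sense is found, the enantiomeric complex is used.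
- Remark on relative configuration: 14, 20 and 27 map onto the target without correction (14 is 7S,8R; 20 is R; 27 is 3S,7S,8R; the change to 7R in the target is a priority change only). The C7/C8 pair of 14 corresponds to the syn adduct of a 2-(alkoxycarbonyl)allylation (C8–O and the C6 branch on the same side of the C9–C8–C7–C11 zigzag). An anti-selective allylation would give the wrong diastereomer, so the pair is set here by epoxide chemistry. A terminal alkenyl epoxide such as 20 cannot be reached by epoxidising an alkene derived from propargyl alcohol; it is made by methylene transfer to the aldehyde and resolution.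

## Structural features

The target is a heliangolide-type germacranolide: a ten-membered carbocycle (C1–C10) carrying a trans-fused α-methylene-γ-butyrolactone across C6–C7, with the ring oxygen on C6. The ring holds a Z-trisubstituted C4=C5 alkene (C15 on C4), a trans C1–C10 epoxide (1R,10R, C14 on C10) and a secondary allylic alcohol at C3 (S). C6, C7 and C8 form a contiguous triad (6R,7R,8R; H6/H7 anti, H7/H8 syn). C8 carries the ester of (2S,3S)-2,3-dimethyloxirane-2-carboxylic acid, which adds two more stereocentres, eight in all. Fragile groups are the exocyclic methylene lactone (Michael acceptor), both epoxides (the ring epoxide is placed for transannular attack by the C3 hydroxyl or the C4 alkene under acid), the epoxy ester (base), and any cyclodeca-1(10),4-diene intermediate (Cope rearrangement on heating). The real difficulty is closing the ten-membered ring with both alkene geometries and the C6–C8 triad intact, and ordering the oxidations so that the ring epoxide arrives late. The key step uses the fact that the C1–C10 epoxide is the oxide of an E-trisubstituted alkene with its methyl on C10, and that the C3 carbinol lies two carbons from C1. This homoallylic alcohol is what forms when a methylaluminated terminal alkyne (C1≡C10) opens a terminal epoxide (C2–C3) at its CH2 carbon.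

## Logic of the disconnections

- **40 back to 38.** The C3 O–Si bond of 39 is cut last. Before it, the C1–O and C10–O bonds of the ring epoxide are removed to give 38. The epoxide is the most acid-labile element and sits within reach of the C3 oxygen, so it should appear only at the end. The gain is a triene in which C1=C10 is the only electron-rich alkene. The demand is a chemo- and face-selective epoxidation and a final desilylation that does not trigger transannular opening.
- **38 back to 35.** The C8 O–acyl bond is cut to give 36 and the enantiopure acid 24; 36 comes from 35 by removing the PMB ether. Attaching 24 as a ready-made unit avoids a diastereoselective epoxidation of an angelate on the ring. The demand is acylation of a hindered secondary alcohol without translactonisation to C8 and without opening either oxirane.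
- **35 back to 31.** The lactone O6–C12 bond is cut and C12 is taken down to the alcohol level, giving the 2-methylene-1,4-diol 32 and its silyl ether 31. The methylene and both lactone carbons are then present from the start as a robust allylic silyl ether. The demand is oxidation of the primary allylic alcohol, through enal and lactol, without touching the secondary C6 carbinol.
- **31 back to 27.** The ring bond C5–C6 is cut, giving the Z-alkenyl iodide aldehyde 30, reached from 27 through 28 and 29. An alkenylchromium addition keeps the Z geometry, tolerates all ethers and forms the allylic C6 carbinol directly. The gain is an acyclic chain. The demand is high dilution, an aldehyde that survives with its C7 centre intact, and the correct face at C6.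
- **27 to 14 and 20.** C1–C2 and C10–C14 are cut together: 27 falls into alkyne 14, epoxide 20 and a methyl donor. This is the most convergent cut of the chain (a C6–C10 half with the masked lactone carbons and a C2–C5 half with the Z-iodoalkene). It creates the E alkene and leaves the C3 carbinol in one operation. The demand is syn methylmetalation with methyl on C10 and SN2 opening at C2 in the presence of an alkenyl iodide.
- **14 back to 5 and 7.** Protecting-group changes lead from 14 through 13, 12 and 11 to diol 10. In 10 the C7–C11 bond is cut, giving epoxy alcohol 5 and the alkenyl bromide 7. Inversion at C7 of a trans epoxide delivers the syn C7/C8 pair from a single catalytic asymmetric step. The acetal route then places PMB on C8 and leaves C6 free. The demand is attack at C2 of the epoxy alcohol and not at C3.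
- **5 back to 1; 7 back to 6.** The epoxide C–O bonds of 5 are removed to give allylic alcohol 4. Its C7=C8 bond is cut through ester 3 into the aldehyde 2 derived from 1 and a two-carbon ylide. 7 is the silyl ether of 6. The demand is handling of a β,γ-alkynyl aldehyde, met by the silyl cap on the alkyne and in-flask trapping.
- **20 back to 15.** The epoxide C2–C3 bond of 20 is cut to aldehyde 18 and a methylene donor, with resolution of racemate 19. 18 comes from alcohol 17, and 17 from 15 by cutting C4–C15 and C5–I. The iodoalkene geometry is fixed by chelation in the first step and carried unchanged. The demand is an efficient kinetic resolution.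
- **24 back to 21.** The carboxyl is taken to the alcohol 23 and the oxirane C–O bonds are removed to give 22, the reduction product of 21. The Z geometry of 21 becomes the cis relationship of the carboxyl and C3 methyl in 24. The demand is useful enantioselectivity with a Z-trisubstituted allylic alcohol.

## Other disconnections considered

**Alternative 1:** The cut is C7–C8. In the forward step SmI2 would reduce the C8 aldehyde of the butenolide aldehyde A2 to a ketyl, which adds to the β-carbon C7 of the butenolide and closes the ten-membered ring onto the preformed lactone, giving A1.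
- In its favour: the lactone and C6 exist before ring closure, so no C6 or C12 protecting groups are needed. The C6 substituent of the butenolide should steer the new bond anti, which is the trans-lactone relationship. On protecting-group count this plan is better than the chosen one.
- Against it: a ketyl–alkene closure of a ten-membered ring has to compete with pinacol coupling and simple aldehyde reduction. The C8 carbinol configuration would be set in the same step with only remote control. A1 lacks C13, so the lactone must later be methylenated through its enolate next to an oxygenated C8, which costs two or three steps and needs protection of the C8 hydroxyl.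
- Comparison: A2 still requires the E C1(10) alkene and the C3 carbinol, which could come from the same methylalumination–epoxide union, so the two plans are equal on that part. The alternative sets two stereocentres in its ring closure and the chosen plan one. Mechanistically the chromium-mediated closure is better precedented for medium rings. Overall step economy is about equal.

**Alternative 2:** The cuts are the C4–C5 and C1–C10 σ bonds. Irradiation of enone A4 with cyclobutene A5 would give the 6-4-4 photoadduct A3, and thermal cycloreversion of the central cyclobutane would open it to the cyclodecadienone A6.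
- In its favour: the ten-membered ring is reached from two small rings without any macrocyclisation. On ring construction this is shorter than the chosen plan and is its better.
- Against it: two chiral partners must combine with the correct regiochemistry (head-to-head) and facial sense. The alkene geometries of A6 (Z at C4, E at C1(10)) depend entirely on the ring-fusion stereochemistry of A3. The cycloreversion needs temperatures at which 1,5-cyclodecadienes can undergo Cope rearrangement. A6 has no C11–C13 unit, so C7 alkylation, C6 reduction, lactonisation and methylenation remain, with C6 and C7 set only by ring conformation.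
- Comparison: shorter to the carbocycle, but weaker on stereochemical predictability and thermal safety. The total step count is likely similar or longer.

**Alternative 3:** The cuts are O–C12 and C11–C12. PdCl2 with SnCl2 and PPh3 under CO would convert the trans ethynyl carbinol A8 into the α-methylene lactone A7, which has the same structure as 35.
- In its favour: carbonyl and methylene are created in one step from CO. C12 and its silyl ether need not be carried, which saves a deprotection and an oxidation, so the late stage is equal or better in step economy. The endgame from A7 is identical to that from 35.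
- Against it: A8 carries a second terminal alkyne (C11≡C13) at C7. It would compete in the methylalumination unless capped, and it makes the C6 aldehyde propargylic and more prone to epimerisation. The palladium–tin–CO medium also meets an allylic carbinol, an allylic silyl ether and a 1,5-diene, with risk of ionisation or isomerisation.
- Comparison: equal in ring construction (both close C5–C6 before the lactone) and better in late-stage atom economy. It conflicts with the chosen key step, which is why C11–C13 are carried here as a 2-propenyl silyl ether.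

Key step: step 17

## Route

**Step 1**
Reactants: 1 4-(trimethylsilyl)but-3-yn-1-ol
Product: 3 ethyl (2E)-6-(trimethylsilyl)hex-2-en-5-ynoate, via 4-(trimethylsilyl)but-3-ynal 2 (not isolated)
Conditions: Dess–Martin periodinane, CH2Cl2, 0 °C to rt; then Ph3P=CHCO2Et, rt
Reagents that add atoms: ethyl (triphenylphosphoranylidene)acetate, CCOC(=O)C=P(c1ccccc1)(c1ccccc1)c1ccccc1
Why: Dess–Martin oxidation gives the isomerisation-prone β,γ-alkynyl aldehyde, which is trapped in the same flask by the stabilised ylide (Wittig olefination, E-selective); the silyl cap on the alkyne suppresses allene formation.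

**Step 2**
Reactants: 3 ethyl (2E)-6-(trimethylsilyl)hex-2-en-5-ynoate
Product: 4 (2E)-6-(trimethylsilyl)hex-2-en-5-yn-1-ol
Conditions: i-Bu2AlH (2.3 equiv), CH2Cl2, −78 °C; aq. potassium sodium tartrate
Reagents that add atoms: none
Why: 1,2-Reduction of the enoate by i-Bu2AlH at low temperature gives the allylic alcohol and leaves the silylalkyne and the doubly activated CH2 untouched.

**Step 3**
Reactants: 4 (2E)-6-(trimethylsilyl)hex-2-en-5-yn-1-ol
Product: 5 [(2R,3R)-3-[3-(trimethylsilyl)prop-2-yn-1-yl]oxiran-2-yl]methanol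
Conditions: Ti(OiPr)4 (10 mol %), D-(−)-diisopropyl tartrate (12 mol %), t-BuOOH, 4 Å molecular sieves, CH2Cl2, −20 °C
Reagents that add atoms: tert-butyl hydroperoxide, CC(C)(C)OO
Why: Sharpless asymmetric epoxidation of an E-disubstituted allylic alcohol; the D-tartrate ligand directs oxygen to the face that gives the 2R,3R epoxy alcohol, which fixes C8 and, after inversion in step 5, C7.

**Step 4**
Reactants: 6 2-bromoprop-2-en-1-ol
Product: 7 [(2-bromoprop-2-en-1-yl)oxy](tert-butyl)dimethylsilane
Conditions: TBSCl, imidazole, CH2Cl2, 0 °C to rt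
Reagents that add atoms: tert-butyldimethylsilyl chloride, CC(C)(C)[Si](C)(C)Cl
Why: Standard silylation of a primary allylic alcohol; the silyl ether masks the future C12 oxygen.

**Step 5**
Reactants: 5 [(2R,3R)-3-[3-(trimethylsilyl)prop-2-yn-1-yl]oxiran-2-yl]methanol; 7 [(2-bromoprop-2-en-1-yl)oxy](tert-butyl)dimethylsilane
Product: 10 (2S,3R)-2-[3-(tert-butyldimethylsilyloxy)prop-1-en-2-yl]-6-(trimethylsilyl)hex-5-yne-1,3-diol, via alkenyllithium 8 (not isolated), via alkenylmagnesium bromide 9 (not isolated)
Conditions: 7 (3 equiv), t-BuLi (6 equiv), Et2O, −78 °C; MgBr2·OEt2, −78 °C; CuI (0.3 equiv), then 5 in THF, −40 to −10 °C; aq. NH4Cl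
Reagents that add atoms: none
Why: Copper-catalysed opening of a trans-2,3-epoxy alcohol by an alkenyl Grignard reagent, steered to C2 by the magnesium alkoxide of the C1 hydroxyl; SN2 inversion at C7 turns the epoxide into the 7S,8R syn pair. Exchange of lithium for magnesium at −78 °C limits β-elimination and silyl migration in the β-silyloxy alkenyl anion.

**Step 6**
Reactants: 10 (2S,3R)-2-[3-(tert-butyldimethylsilyloxy)prop-1-en-2-yl]-6-(trimethylsilyl)hex-5-yne-1,3-diol
Product: 11 tert-butyl({2-[(2S,4R,5S)-2-(4-methoxyphenyl)-4-[3-(trimethylsilyl)prop-2-yn-1-yl]-1,3-dioxan-5-yl]prop-2-en-1-yl}oxy)dimethylsilane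
Conditions: 4-MeOC6H4CH(OMe)2, PPTS (cat.), CH2Cl2, rt
Reagents that add atoms: 4-methoxybenzaldehyde dimethyl acetal, COc1ccc(cc1)C(OC)OC
Why: Acid-catalysed transacetalisation of the 1,3-diol; the 1,3-dioxane forms under thermodynamic control with aryl, propargyl and alkenyl groups all equatorial, which sets the acetal carbon.

**Step 7**
Reactants: 11 tert-butyl({2-[(2S,4R,5S)-2-(4-methoxyphenyl)-4-[3-(trimethylsilyl)prop-2-yn-1-yl]-1,3-dioxan-5-yl]prop-2-en-1-yl}oxy)dimethylsilane
Product: 12 (2S,3R)-2-[3-(tert-butyldimethylsilyloxy)prop-1-en-2-yl]-3-[(4-methoxyphenyl)methoxy]-6-(trimethylsilyl)hex-5-yn-1-ol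
Conditions: i-Bu2AlH (4 equiv), CH2Cl2, −78 to 0 °C; aq. potassium sodium tartrate
Reagents that add atoms: none
Why: Regioselective reductive opening of a 4-methoxybenzylidene acetal: aluminium binds the less hindered primary oxygen and hydride is delivered to the oxocarbenium ion, leaving PMB on the C8 oxygen and the C6 hydroxyl free.

**Step 8**
Reactants: 12 (2S,3R)-2-[3-(tert-butyldimethylsilyloxy)prop-1-en-2-yl]-3-[(4-methoxyphenyl)methoxy]-6-(trimethylsilyl)hex-5-yn-1-ol
Product: 13 (2S,3R)-2-[3-(tert-butyldimethylsilyloxy)prop-1-en-2-yl]-3-[(4-methoxyphenyl)methoxy]hex-5-yn-1-ol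
Conditions: K2CO3 (0.5 equiv), MeOH, rt
Reagents that add atoms: none
Why: Methanolysis of the alkynyl C–Si bond under mild base frees the terminal alkyne; the TBS and PMB ethers are stable to these conditions.

**Step 9**
Reactants: 13 (2S,3R)-2-[3-(tert-butyldimethylsilyloxy)prop-1-en-2-yl]-3-[(4-methoxyphenyl)methoxy]hex-5-yn-1-ol
Product: 14 tert-butyl({2-[(2S,3R)-3-[(4-methoxyphenyl)methoxy]-1-(triethylsilyloxy)hex-5-yn-2-yl]prop-2-en-1-yl}oxy)dimethylsilane (east alkyne; C6 triethylsilyl ether; C8 PMB ether; C12 TBS ether)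
Conditions: TESCl, imidazole, CH2Cl2, 0 °C
Reagents that add atoms: chlorotriethylsilane, CC[Si](Cl)(CC)CC
Why: Silylation of the primary C6 hydroxyl with the most labile of the three silyl groups, so that C6 can be unmasked first after the union.

**Step 10**
Reactants: 15 prop-2-yn-1-ol
Product: 17 (2Z)-3-iodo-2-methylprop-2-en-1-ol, via bis(bromomagnesium) alkenyl alkoxide 16 (not isolated)
Conditions: MeMgBr (3 equiv), CuI (10 mol %), THF, −10 °C to rt; then I2, −78 to 0 °C
Reagents that add atoms: methylmagnesium bromide, C[Mg]Br; iodine, II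
Why: Copper-catalysed, alkoxide-directed anti-carbomagnesiation of a propargylic alcohol puts methyl on the internal carbon and magnesium on the terminal carbon cis to the CH2O group (five-membered chelate); iodinolysis with retention gives the Z-iodoalkene.

**Step 11**
Reactants: 17 (2Z)-3-iodo-2-methylprop-2-en-1-ol
Product: 18 (2Z)-3-iodo-2-methylprop-2-enal
Conditions: MnO2 (activated), CH2Cl2, rt, dark
Reagents that add atoms: none
Why: Allylic oxidation with MnO2 under neutral conditions; exclusion of light and acid guards the Z geometry of the β-iodo enal.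

**Step 12**
Reactants: 18 (2Z)-3-iodo-2-methylprop-2-enal
Product: 19 rac-2-[(1Z)-1-iodoprop-1-en-2-yl]oxirane
Conditions: Me3S+ I−, n-BuLi, THF, −10 °C; then 18, −10 °C to rt
Reagents that add atoms: trimethylsulfonium iodide, C[S+](C)C.[I-]
Why: Corey–Chaykovsky methylene transfer: the sulfonium ylide adds 1,2 to the enal and the betaine closes to the terminal epoxide; the iodoalkene is not involved.

**Step 13**
Reactants: 19 rac-2-[(1Z)-1-iodoprop-1-en-2-yl]oxirane
Product: 20 (2R)-2-[(1Z)-1-iodoprop-1-en-2-yl]oxirane (west epoxide)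
Conditions: (R,R)-(salen)Co(OAc) (1 mol %; salen = N,N′-bis(3,5-di-tert-butylsalicylidene)cyclohexane-1,2-diamine dianion), H2O (0.55 equiv), THF, 0 °C to rt
Reagents that add atoms: none
Why: Jacobsen hydrolytic kinetic resolution of a terminal epoxide: the trivalent cobalt complex hydrolyses the S enantiomer at its CH2 carbon and leaves the R epoxide, which fixes C3 of the target.

**Step 14**
Reactants: 21 angelic acid [(2Z)-2-methylbut-2-enoic acid]
Product: 22 (2Z)-2-methylbut-2-en-1-ol
Conditions: LiAlH4, Et2O, 0 °C
Reagents that add atoms: none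
Why: Hydride reduction of the acid to the allylic alcohol; the trisubstituted alkene is not reduced and the Z geometry is kept at low temperature.

**Step 15**
Reactants: 22 (2Z)-2-methylbut-2-en-1-ol
Product: 23 [(2R,3S)-2,3-dimethyloxiran-2-yl]methanol
Conditions: Ti(OiPr)4 (10 mol %), D-(−)-diethyl tartrate (12 mol %), t-BuOOH, 4 Å molecular sieves, CH2Cl2, −20 °C
Reagents that add atoms: tert-butyl hydroperoxide, CC(C)(C)OO
Why: Sharpless asymmetric epoxidation; the D-tartrate delivers oxygen to the face that gives the 2R,3S epoxy alcohol, and the Z alkene fixes the cis relationship of CH2OH and the C3 methyl.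

**Step 16**
Reactants: 23 [(2R,3S)-2,3-dimethyloxiran-2-yl]methanol
Product: 24 (2S,3S)-2,3-dimethyloxirane-2-carboxylic acid
Conditions: TEMPO (0.2 equiv), PhI(OAc)2 (2.2 equiv), MeCN–H2O (1:1), rt
Reagents that add atoms: water, O
Why: Oxoammonium oxidation of the primary alcohol through the aldehyde hydrate to the acid under near-neutral conditions that spare the oxirane; the descriptor at C2 changes from R to S only because of the new priority of the carboxyl group.

**Step 17**
Reactants: 14 tert-butyl({2-[(2S,3R)-3-[(4-methoxyphenyl)methoxy]-1-(triethylsilyloxy)hex-5-yn-2-yl]prop-2-en-1-yl}oxy)dimethylsilane; 20 (2R)-2-[(1Z)-1-iodoprop-1-en-2-yl]oxirane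
Product: 27 (1Z,3S,5E,8R,9S)-9-[3-(tert-butyldimethylsilyloxy)prop-1-en-2-yl]-1-iodo-8-[(4-methoxyphenyl)methoxy]-2,6-dimethyl-10-(triethylsilyloxy)deca-1,5-dien-3-ol, via alkenyldimethylalane 25 (not isolated), via lithium alkenylalanate 26 (not isolated)
Conditions: Me3Al (2.5 equiv), Cp2ZrCl2 (0.25 equiv), CH2Cl2, 0 °C to rt; volatiles removed in vacuo; hexane–THF, n-BuLi, −78 to 0 °C; then 20 (1.2 equiv), THF, −30 °C to rt; aq. potassium sodium tartrate
Reagents that add atoms: trimethylaluminium, C[Al](C)C
Why: Me3Al and Cp2ZrCl2 generate a methylzirconium species that adds methyl and metal syn across the terminal alkyne of 14, methyl going to the internal carbon C10 and the metal, after exchange back to aluminium, to C1, so that 25 has the E geometry with C14 cis to aluminium (zirconium-catalysed methylalumination of a terminal alkyne, the Negishi carboalumination). n-BuLi converts the Lewis-acidic alane into the nucleophilic lithium alanate 26 before any epoxide is present, so that no free alkyllithium meets the alkenyl iodide of 20. The alkenyl group of 26, the best migrating ligand on aluminium, then displaces the epoxide oxygen at the unsubstituted carbon C2 of 20 in an SN2 opening with retention of alkene geometry; the closest known reaction type is the opening of monosubstituted epoxides by alkenyltrialkylalanates. No ring is closed and no stereocentre is created: C3 of 20 is not touched and arrives as the 3S carbinol, C7 and C8 of 14 are spectators, and the only new stereo-element, the E C1(10) alkene, follows from the syn addition. The step needs regioselective carbometalation (secured by the terminal alkyne and by the inertness of the 1,1-disubstituted C11=C13 alkene under these conditions), transfer of the alkenyl and not of a methyl or butyl group (intrinsic to sp2 ligands on the ate complex), and attack at C2 and not at allylic C3 or in SN2' fashion (secured by the hard, non-Lewis-acidic alanate, by removal of excess Me3Al before the ate complex is made, and by the iodine-bearing trisubstituted C4=C5 alkene, a poor SN2' acceptor). The silyl and PMB ethers are inert to both organoaluminium species.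

**Step 18**
Reactants: 27 (1Z,3S,5E,8R,9S)-9-[3-(tert-butyldimethylsilyloxy)prop-1-en-2-yl]-1-iodo-8-[(4-methoxyphenyl)methoxy]-2,6-dimethyl-10-(triethylsilyloxy)deca-1,5-dien-3-ol
Product: 28 3-O-tert-butyldimethylsilyl ether of 27 (1Z,3S,5E,8R,9S)
Conditions: TBSOTf, 2,6-lutidine, CH2Cl2, −78 °C
Reagents that add atoms: tert-butyldimethylsilyl trifluoromethanesulfonate, CC(C)(C)[Si](C)(C)OS(=O)(=O)C(F)(F)F
Why: Silyl triflate and a hindered base silylate the secondary allylic C3 hydroxyl at low temperature without exchange at the other ethers; the TBS group must outlast the removal of the C6 and C12 silyl groups.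

**Step 19**
Reactants: 28 3-O-tert-butyldimethylsilyl ether of 27
Product: 29 (2S,3R,5E,8S,9Z)-8-(tert-butyldimethylsilyloxy)-2-[3-(tert-butyldimethylsilyloxy)prop-1-en-2-yl]-10-iodo-3-[(4-methoxyphenyl)methoxy]-5,9-dimethyldeca-5,9-dien-1-ol
Conditions: PPTS (0.2 equiv), MeOH–CH2Cl2, 0 °C
Reagents that add atoms: none
Why: Mild acid methanolysis removes the primary triethylsilyl ether much faster than either TBS ether, which frees only the C6 hydroxyl.

**Step 20**
Reactants: 29 (2S,3R,5E,8S,9Z)-8-(tert-butyldimethylsilyloxy)-2-[3-(tert-butyldimethylsilyloxy)prop-1-en-2-yl]-10-iodo-3-[(4-methoxyphenyl)methoxy]-5,9-dimethyldeca-5,9-dien-1-ol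
Product: 30 (2R,3R,5E,8S,9Z)-8-(tert-butyldimethylsilyloxy)-2-[3-(tert-butyldimethylsilyloxy)prop-1-en-2-yl]-10-iodo-3-[(4-methoxyphenyl)methoxy]-5,9-dimethyldeca-5,9-dienal
Conditions: Dess–Martin periodinane, NaHCO3, CH2Cl2, 0 °C; used at once
Reagents that add atoms: none
Why: Buffered Dess–Martin oxidation is neutral and fast, which protects the C7 centre of the β,γ-unsaturated aldehyde from epimerisation and from migration of the alkene into conjugation; the change of the C7 descriptor to R is a priority change only.

**Step 21**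
Reactants: 30 (2R,3R,5E,8S,9Z)-8-(tert-butyldimethylsilyloxy)-2-[3-(tert-butyldimethylsilyloxy)prop-1-en-2-yl]-10-iodo-3-[(4-methoxyphenyl)methoxy]-5,9-dimethyldeca-5,9-dienal
Product: 31 (1R,2Z,4S,6E,9R,10S)-4-(tert-butyldimethylsilyloxy)-10-[3-(tert-butyldimethylsilyloxy)prop-1-en-2-yl]-9-[(4-methoxyphenyl)methoxy]-3,7-dimethylcyclodeca-2,6-dien-1-ol
Conditions: CrCl2 (10 equiv), NiCl2 (5 mol %), degassed DMSO, rt, 0.003 M, slow addition
Reagents that add atoms: none
Why: Nozaki–Hiyama–Kishi reaction: zerovalent nickel inserts into the C5–I bond, the alkenyl group passes to trivalent chromium with retention of the Z geometry and adds to the C6 aldehyde, closing the ten-membered ring by C5–C6 bond formation. C6 should be set by the approach that keeps the 2-propenyl branch on C7 antiperiplanar to the forming bond and the C8 arm gauche, which gives the 6R carbinol with H6 anti to H7.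

**Step 22**
Reactants: 31 (1R,2Z,4S,6E,9R,10S)-4-(tert-butyldimethylsilyloxy)-10-[3-(tert-butyldimethylsilyloxy)prop-1-en-2-yl]-9-[(4-methoxyphenyl)methoxy]-3,7-dimethylcyclodeca-2,6-dien-1-ol
Product: 32 (1R,2Z,4S,6E,9R,10S)-4-(tert-butyldimethylsilyloxy)-10-(3-hydroxyprop-1-en-2-yl)-9-[(4-methoxyphenyl)methoxy]-3,7-dimethylcyclodeca-2,6-dien-1-ol
Conditions: HF·pyridine, pyridine, THF, 0 °C
Reagents that add atoms: none
Why: Buffered fluoride cleaves the unhindered primary allylic TBS ether faster than the secondary TBS ether at C3, which is flanked by the C4 alkene and the ring.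

**Step 23**
Reactants: 32 (1R,2Z,4S,6E,9R,10S)-4-(tert-butyldimethylsilyloxy)-10-(3-hydroxyprop-1-en-2-yl)-9-[(4-methoxyphenyl)methoxy]-3,7-dimethylcyclodeca-2,6-dien-1-ol
Product: 35 (1(10)E,3S,4Z,6R,7R,8R)-3-(tert-butyldimethylsilyloxy)-8-[(4-methoxyphenyl)methoxy]germacra-1(10),4,11(13)-trien-12,6-olide, via hydroxy enal 33 (not isolated), via lactol 34 (not isolated)
Conditions: TEMPO (0.2 equiv), PhI(OAc)2 (2.5 equiv), CH2Cl2, rt
Reagents that add atoms: none
Why: Oxidative lactonisation of a 2-methylene-1,4-diol: the oxoammonium salt oxidises the primary allylic alcohol in preference to the secondary C6 carbinol, the C6 hydroxyl adds to the enal, and the lactol is oxidised to the trans-fused α-methylene lactone; C6 and C7 are unchanged.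

**Step 24**
Reactants: 35 (1(10)E,3S,4Z,6R,7R,8R)-3-(tert-butyldimethylsilyloxy)-8-[(4-methoxyphenyl)methoxy]germacra-1(10),4,11(13)-trien-12,6-olide
Product: 36 (1(10)E,3S,4Z,6R,7R,8R)-3-(tert-butyldimethylsilyloxy)-8-hydroxygermacra-1(10),4,11(13)-trien-12,6-olide
Conditions: DDQ (1.5 equiv), CH2Cl2–pH 7 phosphate buffer, 0 °C
Reagents that add atoms: none
Why: Oxidative cleavage of the PMB ether by DDQ through the benzylic cation and its hemiacetal; the buffer keeps the medium neutral, and the silyl ether, lactone and isolated alkenes are not affected at 0 °C.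

**Step 25**
Reactants: 36 (1(10)E,3S,4Z,6R,7R,8R)-3-(tert-butyldimethylsilyloxy)-8-hydroxygermacra-1(10),4,11(13)-trien-12,6-olide; 24 (2S,3S)-2,3-dimethyloxirane-2-carboxylic acid
Product: 38 (1(10)E,3S,4Z,6R,7R,8R)-3-(tert-butyldimethylsilyloxy)-8-{[(2S,3S)-2,3-dimethyloxirane-2-carbonyl]oxy}germacra-1(10),4,11(13)-trien-12,6-olide, via mixed anhydride 37 (not isolated)
Conditions: 24, 2,4,6-trichlorobenzoyl chloride, Et3N, toluene, rt; then 36, DMAP, toluene, rt
Reagents that add atoms: none
Why: Yamaguchi esterification: DMAP attacks the less hindered aliphatic carbonyl of the mixed anhydride and transfers the epoxy acyl group to the hindered C8 hydroxyl; no alkoxide is formed, so translactonisation to C8 is avoided, and neither stereocentre of 24 is at risk.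

**Step 26**
Reactants: 38 (1(10)E,3S,4Z,6R,7R,8R)-3-(tert-butyldimethylsilyloxy)-8-{[(2S,3S)-2,3-dimethyloxirane-2-carbonyl]oxy}germacra-1(10),4,11(13)-trien-12,6-olide
Product: 39 (1R,3S,4Z,6R,7R,8R,10R)-3-(tert-butyldimethylsilyloxy)-8-{[(2S,3S)-2,3-dimethyloxirane-2-carbonyl]oxy}-1,10-epoxygermacra-4,11(13)-dien-12,6-olide
Conditions: mCPBA (1.1 equiv), NaHCO3, CH2Cl2, 0 °C
Reagents that add atoms: 3-chloroperoxybenzoic acid, OOC(=O)c1cccc(Cl)c1
Why: Peracid (Prilezhaev) epoxidation of the most nucleophilic alkene: C1=C10 has no allylic oxygen, whereas C4=C5 is flanked by two allylic C–O bonds and C11=C13 is conjugated to the lactone. The E geometry gives the trans epoxide, and attack on the exposed outer face of the ring alkene is expected to give the 1R,10R isomer.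

**Step 27**
Reactants: 39 (1R,3S,4Z,6R,7R,8R,10R)-3-(tert-butyldimethylsilyloxy)-8-{[(2S,3S)-2,3-dimethyloxirane-2-carbonyl]oxy}-1,10-epoxygermacra-4,11(13)-dien-12,6-olide
Product: 40 (1R,3S,4Z,6R,7R,8R,10R)-1,10-epoxy-3-hydroxy-8-{[(2S,3S)-2,3-dimethyloxirane-2-carbonyl]oxy}germacra-4,11(13)-dien-12,6-olide (CNP0268255.2)
Conditions: HF·pyridine, excess pyridine, THF, 0 °C to rt
Reagents that add atoms: none
Why: Fluoride-driven cleavage of the secondary silyl ether; the large excess of pyridine buffers the acid so that neither oxirane is opened and the esters and methylene lactone are left alone.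

## Compound list

1 | 4-(trimethylsilyl)but-3-yn-1-ol | C[Si](C)(C)C#CCCO | starting material
2 | 4-(trimethylsilyl)but-3-ynal | C[Si](C)(C)C#CCC=O | intermediate
3 | ethyl (2E)-6-(trimethylsilyl)hex-2-en-5-ynoate | CCOC(=O)/C=C/CC#C[Si](C)(C)C | intermediate
4 | (2E)-6-(trimethylsilyl)hex-2-en-5-yn-1-ol | OC/C=C/CC#C[Si](C)(C)C | intermediate
5 | [(2R,3R)-3-[3-(trimethylsilyl)prop-2-yn-1-yl]oxiran-2-yl]methanol | C[Si](C)(C)C#CC[C@H]1O[C@@H]1CO | intermediate
6 | 2-bromoprop-2-en-1-ol | C=C(Br)CO | starting material
7 | [(2-bromoprop-2-en-1-yl)oxy](tert-butyl)dimethylsilane | C=C(Br)CO[Si](C)(C)C(C)(C)C | intermediate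
8 | [3-(tert-butyldimethylsilyloxy)prop-1-en-2-yl]lithium | [Li]C(=C)CO[Si](C)(C)C(C)(C)C | intermediate
9 | bromo[3-(tert-butyldimethylsilyloxy)prop-1-en-2-yl]magnesium | Br[Mg]C(=C)CO[Si](C)(C)C(C)(C)C | intermediate
10 | (2S,3R)-2-[3-(tert-butyldimethylsilyloxy)prop-1-en-2-yl]-6-(trimethylsilyl)hex-5-yne-1,3-diol | C[Si](C)(C)C#CC[C@@H](O)[C@@H](C(=C)CO[Si](C)(C)C(C)(C)C)CO | intermediate
11 | tert-butyl({2-[(2S,4R,5S)-2-(4-methoxyphenyl)-4-[3-(trimethylsilyl)prop-2-yn-1-yl]-1,3-dioxan-5-yl]prop-2-en-1-yl}oxy)dimethylsilane | COc1ccc(cc1)[C@H]1OC[C@H](C(=C)CO[Si](C)(C)C(C)(C)C)[C@@H](CC#C[Si](C)(C)C)O1 | intermediate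
12 | (2S,3R)-2-[3-(tert-butyldimethylsilyloxy)prop-1-en-2-yl]-3-[(4-methoxyphenyl)methoxy]-6-(trimethylsilyl)hex-5-yn-1-ol | C[Si](C)(C)C#CC[C@@H](OCc1ccc(OC)cc1)[C@@H](C(=C)CO[Si](C)(C)C(C)(C)C)CO | intermediate
13 | (2S,3R)-2-[3-(tert-butyldimethylsilyloxy)prop-1-en-2-yl]-3-[(4-methoxyphenyl)methoxy]hex-5-yn-1-ol | C#CC[C@@H](OCc1ccc(OC)cc1)[C@@H](C(=C)CO[Si](C)(C)C(C)(C)C)CO | intermediate
14 | tert-butyl({2-[(2S,3R)-3-[(4-methoxyphenyl)methoxy]-1-(triethylsilyloxy)hex-5-yn-2-yl]prop-2-en-1-yl}oxy)dimethylsilane (east alkyne) | C#CC[C@@H](OCc1ccc(OC)cc1)[C@@H](C(=C)CO[Si](C)(C)C(C)(C)C)CO[Si](CC)(CC)CC | intermediate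
15 | prop-2-yn-1-ol | C#CCO | starting material
16 | bromo[(1Z)-3-(bromomagnesiooxy)-2-methylprop-1-en-1-yl]magnesium | Br[Mg]/C=C(/C)CO[Mg]Br | intermediate
17 | (2Z)-3-iodo-2-methylprop-2-en-1-ol | I/C=C(/C)CO | intermediate
18 | (2Z)-3-iodo-2-methylprop-2-enal | I/C=C(/C)C=O | intermediate
19 | rac-2-[(1Z)-1-iodoprop-1-en-2-yl]oxirane (racemate, stereocentre not specified) | I/C=C(/C)C1CO1 | intermediate
20 | (2R)-2-[(1Z)-1-iodoprop-1-en-2-yl]oxirane (west epoxide) | I/C=C(/C)[C@@H]1CO1 | intermediate
21 | angelic acid, (2Z)-2-methylbut-2-enoic acid | C/C=C(/C)C(=O)O | starting material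
22 | (2Z)-2-methylbut-2-en-1-ol | C/C=C(/C)CO | intermediate
23 | [(2R,3S)-2,3-dimethyloxiran-2-yl]methanol | OC[C@@]1(C)O[C@H]1C | intermediate
24 | (2S,3S)-2,3-dimethyloxirane-2-carboxylic acid | OC(=O)[C@@]1(C)O[C@H]1C | intermediate
25 | dimethyl{(1E,4R,5S)-5-[3-(tert-butyldimethylsilyloxy)prop-1-en-2-yl]-4-[(4-methoxyphenyl)methoxy]-2-methyl-6-(triethylsilyloxy)hex-1-en-1-yl}alumane | C[Al](C)/C=C(\C)C[C@@H](OCc1ccc(OC)cc1)[C@@H](C(=C)CO[Si](C)(C)C(C)(C)C)CO[Si](CC)(CC)CC | intermediate
26 | lithium butyl(dimethyl){(1E,4R,5S)-5-[3-(tert-butyldimethylsilyloxy)prop-1-en-2-yl]-4-[(4-methoxyphenyl)methoxy]-2-methyl-6-(triethylsilyloxy)hex-1-en-1-yl}alanate | [Li+].CCCC[Al-](C)(C)/C=C(\C)C[C@@H](OCc1ccc(OC)cc1)[C@@H](C(=C)CO[Si](C)(C)C(C)(C)C)CO[Si](CC)(CC)CC | intermediate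
27 | (1Z,3S,5E,8R,9S)-9-[3-(tert-butyldimethylsilyloxy)prop-1-en-2-yl]-1-iodo-8-[(4-methoxyphenyl)methoxy]-2,6-dimethyl-10-(triethylsilyloxy)deca-1,5-dien-3-ol | I/C=C(/C)[C@@H](O)C/C=C(\C)C[C@@H](OCc1ccc(OC)cc1)[C@@H](C(=C)CO[Si](C)(C)C(C)(C)C)CO[Si](CC)(CC)CC | intermediate
28 | 3-O-tert-butyldimethylsilyl ether of 27 (1Z,3S,5E,8R,9S) | I/C=C(/C)[C@@H](O[Si](C)(C)C(C)(C)C)C/C=C(\C)C[C@@H](OCc1ccc(OC)cc1)[C@@H](C(=C)CO[Si](C)(C)C(C)(C)C)CO[Si](CC)(CC)CC | intermediate
29 | (2S,3R,5E,8S,9Z)-8-(tert-butyldimethylsilyloxy)-2-[3-(tert-butyldimethylsilyloxy)prop-1-en-2-yl]-10-iodo-3-[(4-methoxyphenyl)methoxy]-5,9-dimethyldeca-5,9-dien-1-ol | I/C=C(/C)[C@@H](O[Si](C)(C)C(C)(C)C)C/C=C(\C)C[C@@H](OCc1ccc(OC)cc1)[C@@H](C(=C)CO[Si](C)(C)C(C)(C)C)CO | intermediate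
30 | (2R,3R,5E,8S,9Z)-8-(tert-butyldimethylsilyloxy)-2-[3-(tert-butyldimethylsilyloxy)prop-1-en-2-yl]-10-iodo-3-[(4-methoxyphenyl)methoxy]-5,9-dimethyldeca-5,9-dienal | I/C=C(/C)[C@@H](O[Si](C)(C)C(C)(C)C)C/C=C(\C)C[C@@H](OCc1ccc(OC)cc1)[C@@H](C(=C)CO[Si](C)(C)C(C)(C)C)C=O | intermediate
31 | (1R,2Z,4S,6E,9R,10S)-4-(tert-butyldimethylsilyloxy)-10-[3-(tert-butyldimethylsilyloxy)prop-1-en-2-yl]-9-[(4-methoxyphenyl)methoxy]-3,7-dimethylcyclodeca-2,6-dien-1-ol | O[C@@H]1/C=C(/C)[C@@H](O[Si](C)(C)C(C)(C)C)C/C=C(\C)C[C@@H](OCc2ccc(OC)cc2)[C@H]1C(=C)CO[Si](C)(C)C(C)(C)C | intermediate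
32 | (1R,2Z,4S,6E,9R,10S)-4-(tert-butyldimethylsilyloxy)-10-(3-hydroxyprop-1-en-2-yl)-9-[(4-methoxyphenyl)methoxy]-3,7-dimethylcyclodeca-2,6-dien-1-ol | O[C@@H]1/C=C(/C)[C@@H](O[Si](C)(C)C(C)(C)C)C/C=C(\C)C[C@@H](OCc2ccc(OC)cc2)[C@H]1C(=C)CO | intermediate
33 | C12 enal of 32 (2-substituted prop-2-enal with free C6 hydroxyl; ring stereochemistry as in 32) | O[C@@H]1/C=C(/C)[C@@H](O[Si](C)(C)C(C)(C)C)C/C=C(\C)C[C@@H](OCc2ccc(OC)cc2)[C@H]1C(=C)C=O | intermediate
34 | C12 lactol of 35 (anomeric centre not specified; other centres as in 35) | C=C1C(O)O[C@@H]2/C=C(/C)[C@@H](O[Si](C)(C)C(C)(C)C)C/C=C(\C)C[C@@H](OCc3ccc(OC)cc3)[C@@H]12 | intermediate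
35 | (1(10)E,3S,4Z,6R,7R,8R)-3-(tert-butyldimethylsilyloxy)-8-[(4-methoxyphenyl)methoxy]germacra-1(10),4,11(13)-trien-12,6-olide | C=C1C(=O)O[C@@H]2/C=C(/C)[C@@H](O[Si](C)(C)C(C)(C)C)C/C=C(\C)C[C@@H](OCc3ccc(OC)cc3)[C@@H]12 | intermediate
36 | (1(10)E,3S,4Z,6R,7R,8R)-3-(tert-butyldimethylsilyloxy)-8-hydroxygermacra-1(10),4,11(13)-trien-12,6-olide | C=C1C(=O)O[C@@H]2/C=C(/C)[C@@H](O[Si](C)(C)C(C)(C)C)C/C=C(\C)C[C@@H](O)[C@@H]12 | intermediate
37 | (2S,3S)-2,3-dimethyloxirane-2-carboxylic 2,4,6-trichlorobenzoic anhydride | Clc1cc(Cl)c(C(=O)OC(=O)[C@@]2(C)O[C@H]2C)c(Cl)c1 | intermediate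
38 | (1(10)E,3S,4Z,6R,7R,8R)-3-(tert-butyldimethylsilyloxy)-8-{[(2S,3S)-2,3-dimethyloxirane-2-carbonyl]oxy}germacra-1(10),4,11(13)-trien-12,6-olide | C=C1C(=O)O[C@@H]2/C=C(/C)[C@@H](O[Si](C)(C)C(C)(C)C)C/C=C(\C)C[C@@H](OC(=O)[C@@]3(C)O[C@H]3C)[C@@H]12 | intermediate
39 | (1R,3S,4Z,6R,7R,8R,10R)-3-(tert-butyldimethylsilyloxy)-8-{[(2S,3S)-2,3-dimethyloxirane-2-carbonyl]oxy}-1,10-epoxygermacra-4,11(13)-dien-12,6-olide | C=C1C(=O)O[C@@H]2/C=C(/C)[C@@H](O[Si](C)(C)C(C)(C)C)C[C@H]3O[C@]3(C)C[C@@H](OC(=O)[C@@]3(C)O[C@H]3C)[C@@H]12 | intermediate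
40 | (1R,3S,4Z,6R,7R,8R,10R)-1,10-epoxy-3-hydroxy-8-{[(2S,3S)-2,3-dimethyloxirane-2-carbonyl]oxy}germacra-4,11(13)-dien-12,6-olide (CNP0268255.2) | C=C1C(=O)O[C@@H]2/C=C(/C)[C@@H](O)C[C@H]3O[C@]3(C)C[C@@H](OC(=O)[C@@]3(C)O[C@H]3C)[C@@H]12 | target

## Step count and least certain steps

Total: 27 steps. Longest linear sequence: 19 steps (steps 1–3, 5–9 and 17–27, from 1 to 40).

**Step 17 (key step).** The most likely failures are transfer of a methyl or butyl group from the alanate in place of the alkenyl group, opening or rearrangement of the allylic epoxide at C3 by residual Lewis-acidic alane, and halogen–metal exchange at the alkenyl iodide of 20. All three come from having organoaluminium species of mixed reactivity next to a sensitive electrophile. The fallback sets out from 14, makes the same two bonds stepwise and postpones the iodoalkene: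
- Methylalumination of 14 as in step 17 followed by iodinolysis would give the (E)-alkenyl iodide F1.
- Iodine–lithium exchange with t-BuLi at −78 °C would give the alkenyllithium F2.
- In the presence of BF3·OEt2, F2 would open (2R)-trimethyl(oxiran-2-ylethynyl)silane F3 at its CH2 carbon (no alkenyl iodide is present to scramble). F3 would be made from 3-(trimethylsilyl)prop-2-ynal by the methylenation and resolution of steps 12 and 13. The product is the silylated propargylic alcohol F4.
- K2CO3 in MeOH would give the terminal alkyne F5.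
- The alkoxide-directed anti-methylmagnesiation and iodinolysis of step 10 (MeMgBr, CuI, then I2) would turn the propargylic alcohol into the Z-iodoalkene. The fallback comes back to the route at 27.

**Step 21.** The likely problems are poor facial selectivity at C6 in the ring-forming addition, since the preference of the acyclic α-centre and that of the forming ring need not coincide, and loss of the C7 configuration in the aldehyde before closure. The fallback sets out from 30. If the closure under the same chromium conditions gives mainly the 6S carbinol F6, the configuration is corrected by a Mitsunobu reaction (4-nitrobenzoic acid, PPh3, diisopropyl azodicarboxylate) to the inverted 4-nitrobenzoate F7. Methanolysis (K2CO3, MeOH) then returns to the route at 31.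

**Step 5.** The likely problem is competing attack at C3 of the epoxy alcohol, which gives the 1,2-diol, because the propargyl group at C3 is small; base-induced elimination at the propargylic CH2 is a second risk. The fallback sets out from 5 and relies on electronic control of regiochemistry:
- Oxidation of 5 (TEMPO, PhI(OAc)2, aqueous MeCN) would give the glycidic acid F8, and methylation (MeI, K2CO3, DMF) the methyl glycidate F9.
- The organocopper reagent from 9 and CuI would attack F9 at the ester-activated α-carbon C7 with inversion, giving the hydroxy ester F10.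
- Reduction with i-Bu2AlH returns to the route at 10.

**Step 26.** The likely problem is peracid attack on the wrong face of the C1(10) alkene, since face selection rests only on the conformation of the ten-membered ring; some epoxidation of C4=C5 is a lesser risk. The fallback sets out from 38 and replaces substrate control by reagent control: Shi epoxidation with the D-fructose-derived ketone and KHSO5 in buffered MeCN–dimethoxymethane–water. For an E-trisubstituted alkene this is expected to deliver the R,R epoxide. It returns to the route at 39 and makes no new compound.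

**Step 27.** The likely problem is opening of the C1–C10 epoxide by the freed C3 hydroxyl across the ring, or acid-induced rearrangement of the epoxide, during fluoride treatment. The fallback sets out from 38 and changes the order of events. The silyl ether is removed first (HF·pyridine, pyridine, THF), when no ring epoxide is present, to give the 3-hydroxy triene ester F11. F11 is then epoxidised at C1=C10 under buffered conditions (mCPBA, NaHCO3, or dimethyldioxirane in acetone), which reaches the route again at 40.

## Further compounds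

F1 | step 17 | tert-butyl({2-[(2S,3R,5E)-6-iodo-3-[(4-methoxyphenyl)methoxy]-5-methyl-1-(triethylsilyloxy)hex-5-en-2-yl]prop-2-en-1-yl}oxy)dimethylsilane | I/C=C(\C)C[C@@H](OCc1ccc(OC)cc1)[C@@H](C(=C)CO[Si](C)(C)C(C)(C)C)CO[Si](CC)(CC)CC
F2 | step 17 | alkenyllithium from F1 (lithium in place of iodine, E) | [Li]/C=C(\C)C[C@@H](OCc1ccc(OC)cc1)[C@@H](C(=C)CO[Si](C)(C)C(C)(C)C)CO[Si](CC)(CC)CC
F3 | step 17 | (2R)-trimethyl(oxiran-2-ylethynyl)silane | C[Si](C)(C)C#C[C@@H]1CO1
F4 | step 17 | (3S,5E,8R,9S)-9-[3-(tert-butyldimethylsilyloxy)prop-1-en-2-yl]-8-[(4-methoxyphenyl)methoxy]-6-methyl-10-(triethylsilyloxy)-1-(trimethylsilyl)dec-5-en-1-yn-3-ol | C[Si](C)(C)C#C[C@@H](O)C/C=C(\C)C[C@@H](OCc1ccc(OC)cc1)[C@@H](C(=C)CO[Si](C)(C)C(C)(C)C)CO[Si](CC)(CC)CC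
F5 | step 17 | (3S,5E,8R,9S)-9-[3-(tert-butyldimethylsilyloxy)prop-1-en-2-yl]-8-[(4-methoxyphenyl)methoxy]-6-methyl-10-(triethylsilyloxy)dec-5-en-1-yn-3-ol | C#C[C@@H](O)C/C=C(\C)C[C@@H](OCc1ccc(OC)cc1)[C@@H](C(=C)CO[Si](C)(C)C(C)(C)C)CO[Si](CC)(CC)CC
F6 | step 21 | C6 epimer of 31 (6S; other centres as in 31) | O[C@H]1/C=C(/C)[C@@H](O[Si](C)(C)C(C)(C)C)C/C=C(\C)C[C@@H](OCc2ccc(OC)cc2)[C@H]1C(=C)CO[Si](C)(C)C(C)(C)C
F7 | step 21 | 4-nitrobenzoate ester of 31 (6R) | O=C(O[C@@H]1/C=C(/C)[C@@H](O[Si](C)(C)C(C)(C)C)C/C=C(\C)C[C@@H](OCc2ccc(OC)cc2)[C@H]1C(=C)CO[Si](C)(C)C(C)(C)C)c1ccc(cc1)[N+](=O)[O-]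
F8 | step 5 | (2S,3R)-3-[3-(trimethylsilyl)prop-2-yn-1-yl]oxirane-2-carboxylic acid | C[Si](C)(C)C#CC[C@H]1O[C@@H]1C(=O)O
F9 | step 5 | methyl (2S,3R)-3-[3-(trimethylsilyl)prop-2-yn-1-yl]oxirane-2-carboxylate | C[Si](C)(C)C#CC[C@H]1O[C@@H]1C(=O)OC
F10 | step 5 | methyl (2R,3R)-2-[3-(tert-butyldimethylsilyloxy)prop-1-en-2-yl]-3-hydroxy-6-(trimethylsilyl)hex-5-ynoate | C[Si](C)(C)C#CC[C@@H](O)[C@@H](C(=C)CO[Si](C)(C)C(C)(C)C)C(=O)OC
F0 | step 26 | none | none
F11 | step 27 | (1(10)E,3S,4Z,6R,7R,8R)-3-hydroxy-8-{[(2S,3S)-2,3-dimethyloxirane-2-carbonyl]oxy}germacra-1(10),4,11(13)-trien-12,6-olide | C=C1C(=O)O[C@@H]2/C=C(/C)[C@@H](O)C/C=C(\C)C[C@@H](OC(=O)[C@@]3(C)O[C@H]3C)[C@@H]12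
A1 | alternative 1 | (1(10)E,4Z)-3-(tert-butyldimethylsilyloxy)-8-hydroxy-13-norgermacra-1(10),4-dien-12,6-olide (trans-fused; C3, C6, C7 and C8 as in the target) | C1C(=O)O[C@@H]2/C=C(/C)[C@@H](O[Si](C)(C)C(C)(C)C)C/C=C(\C)C[C@@H](O)[C@@H]12
A2 | alternative 1 | 5-[(1Z,3S,5E)-3-(tert-butyldimethylsilyloxy)-2,6-dimethyl-8-oxoocta-1,5-dien-1-yl]furan-2(5H)-one (C6 as in the target) | O=C1C=C[C@H](O1)/C=C(/C)[C@@H](O[Si](C)(C)C(C)(C)C)C/C=C(\C)CC=O
A3 | alternative 2 | cis-anti-cis head-to-head 6-4-4 tricyclic photoadduct (ketone at C6; C3 tert-butyldimethylsilyl ether; C8 triethylsilyl ether) | O=C1C[C@H](O[Si](CC)(CC)CC)C[C@@]2(C)[C@@H]1[C@@]1(C)[C@@H]2C[C@@H]1O[Si](C)(C)C(C)(C)C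
A4 | alternative 2 | (5R)-3-methyl-5-(triethylsilyloxy)cyclohex-2-en-1-one | O=C1C[C@H](O[Si](CC)(CC)CC)CC(C)=C1
A5 | alternative 2 | (4S)-4-(tert-butyldimethylsilyloxy)-1-methylcyclobut-1-ene | CC1=CC[C@@H]1O[Si](C)(C)C(C)(C)C
A6 | alternative 2 | (2Z,6E)-4-(tert-butyldimethylsilyloxy)-3,7-dimethyl-9-(triethylsilyloxy)cyclodeca-2,6-dien-1-one (C3 and C8 as in the target) | O=C1/C=C(/C)[C@@H](O[Si](C)(C)C(C)(C)C)C/C=C(\C)C[C@@H](O[Si](CC)(CC)CC)C1
A7 | alternative 3 | (1(10)E,3S,4Z,6R,7R,8R)-3-(tert-butyldimethylsilyloxy)-8-[(4-methoxyphenyl)methoxy]germacra-1(10),4,11(13)-trien-12,6-olide (same structure as 35) | C=C1C(=O)O[C@@H]2/C=C(/C)[C@@H](O[Si](C)(C)C(C)(C)C)C/C=C(\C)C[C@@H](OCc3ccc(OC)cc3)[C@@H]12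
A8 | alternative 3 | (2Z,6E)-4-(tert-butyldimethylsilyloxy)-10-ethynyl-9-[(4-methoxyphenyl)methoxy]-3,7-dimethylcyclodeca-2,6-dien-1-ol (C3, C6, C7 and C8 as in the target) | C#C[C@H]1[C@H](O)/C=C(/C)[C@@H](O[Si](C)(C)C(C)(C)C)C/C=C(\C)C[C@H]1OCc1ccc(OC)cc1
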